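**Strategy.** Ring A is disconnected between the adjacent carbinol carbons C2 and C3 (drimane numbering), C3 lying next to the quaternary C4. Both are traced back to ester carbons, so one sodium/chlorotrimethylsilane acyloin condensation forms the C2–C3 bond, closes ring A as a trans-decalin and places both ring-A oxygens as an enediol bis(silyl ether). The precursor is a ring-B cyclohexane, made from (S)-carvone, carrying the quaternary C10 (CH3, CH2CO2Me), the trans C5 arm C(CH3)2CO2Me and a dioxolane-masked C9 ketone. That ketone later serves to introduce C12, the C7 alkene and the C11 coumarinyl ether.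

Key step: step 5

Remark on numbering: carbons carry drimane numbers throughout (C1 to C10 in the decalin, C11 on C9, C12 the methyl on C8). The target is (2S,3S,5S,9R,10R), the antipodal (ent) drimane series, which is why the (S) enantiomer of carvone is needed.

Remark on the chemistry: the ketol released from the acyloin product is assumed to be an interconverting pair of regioisomers of unknown proportion; step 6 is chosen so that both should lead to the same diol.

**Step 1**
Reactants: 1 (S)-carvone; 2 methyl trimethylsilyl dimethylketene acetal
Product: 3 silyl enol ether carrying the C(CH3)2CO2Me arm at C5, trans to the isopropenyl group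
Conditions: Tf2NH (2 mol %), CH2Cl2, −78 °C
Reagents that add atoms: none
Why: Mukaiyama–Michael addition in which the silyl Lewis acid formed from Tf2NH activates the enone, the ketene acetal attacks C5 axially on the face opposite the C7 isopropenyl group (the usual course of conjugate additions to carvone, which sets C5), and silyl transfer to the enolate oxygen leaves a regiodefined enol ether.

**Step 2**
Reactants: 3 silyl enol ether; 4 methyl bromoacetate
Product: 6 isopropenyl keto diester with quaternary C10, via tris(dimethylamino)sulfonium enolate 5 (not isolated)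
Conditions: (Me2N)3S+ Me3SiF2− (TASF), THF, −78 °C → rt
Reagents that add atoms: none
Why: Fluoride-promoted regiospecific enolate alkylation, in which desilylation releases the C9–C10 enolate and the bromoacetate attacks C10 on the face anti to the bulky C5 arm, so that CH2CO2Me ends trans to that arm (this sets C10).

**Step 3**
Reactants: 6 isopropenyl keto diester
Product: 8 keto diester with C7 as CH2, via α-methoxy hydroperoxide 7 (not isolated)
Conditions: O3, MeOH, −78 °C; then FeSO4·7H2O, PhSH, −78 °C → rt
Reagents that add atoms: none
Why: Ozonolytic hydrodealkenylation, in which the divalent iron salt reduces the hydroperoxide to an alkoxy radical that loses methyl acetate by β-scission and the secondary C7 radical takes hydrogen from the thiol; C7 becomes CH2, so no stereocentre is involved.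

**Step 4**
Reactants: 8 keto diester
Product: 9 dioxolane diester (key-step precursor)
Conditions: Me3SiOCH2CH2OSiMe3, Me3SiOTf (cat.), CH2Cl2, −78 → −20 °C
Reagents that add atoms: 1,2-bis(trimethylsilyloxy)ethane, C[Si](C)(C)OCCO[Si](C)(C)C
Why: Aprotic ketalisation with the bis-silyl ether of ethylene glycol under silyl triflate catalysis, a method that converts α-quaternary cyclohexanones and leaves both methyl esters untouched.

**Step 5 (key step)**
Reactants: 9 dioxolane diester
Product: 10 trans-decalin enediol bis(trimethylsilyl) ether with the C9 dioxolane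
Conditions: Na (dispersion, 4.5 equiv), Me3SiCl (6 equiv), toluene, reflux, slow addition of 9
Reagents that add atoms: chlorotrimethylsilane, C[Si](C)(C)Cl
Why: Sodium transfers single electrons to both ester carbonyls, the radical anions at C2 and C3 couple, two methoxides leave to give the 2,3-dione stage, and two further electrons give the enediolate, which the silyl chloride caps on both oxygens. The closest known reaction type is the acyloin condensation of 1,6-diesters run with chlorotrimethylsilane trapping (Rühlmann variant), the standard entry to six-membered acyloins. Ring A closes as a six-membered carbocycle by intramolecular reductive carbonyl–carbonyl coupling of the two arms, which sit trans-diequatorial on ring B, so the trans ring fusion already fixed at C5 and C10 is carried over. No stereocentre is created, since C2 and C3 emerge sp2. The selectivity needed is chemoselectivity over Dieckmann closure from C1 onto the C3 ester and over ketyl chemistry at C9; the silyl chloride removes the methoxide base, the C3 ester cannot enolise, and C9 is masked as the dioxolane.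

**Step 6**
Reactants: 10 enediol bis(trimethylsilyl) ether
Product: 13 trans-diequatorial 2,3-diol with the C9 dioxolane, via 2-hydroxy-3-oxo ketol 11 (not isolated), via 3-hydroxy-2-oxo ketol 12 (not isolated)
Conditions: NaOn-Pr, n-PrOH, rt (argon); then Na, n-PrOH, reflux
Reagents that add atoms: none
Why: Alkoxide cleaves both silyl ethers to the base-equilibrated ketols, and a Bouveault–Blanc-type dissolving-metal reduction then converts either carbonyl into the more stable equatorial carbinol (as sodium in alcohol does with ring ketones flanked by two syn-axial methyl groups, where hydride reagents give the axial alcohol), so both ketols should converge on the diol with 3-OH cis and 2-OH trans to the C10 methyl (C2 and C3 set under thermodynamic control).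

**Step 7**
Reactants: 13 diol dioxolane
Product: 14 acetonide ketone (free C9 ketone)
Conditions: acetone/Me2C(OMe)2 (4:1), TsOH·H2O (cat.), rt
Reagents that add atoms: 2,2-dimethoxypropane, COC(C)(C)OC
Why: Acid-catalysed transketalisation, in which the glycol of the strained α-quaternary dioxolane is handed to the solvent acetone while the diol is tied up as its acetonide, and the hindered C9 ketone does not re-ketalise in excess acetone.

**Step 8**
Reactants: 14 acetonide ketone
Product: 16 C8-methyl ketone (C8 epimer mixture), via lithium enolate 15 (not isolated)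
Conditions: LiN(i-Pr)2, THF, −78 °C; then MeI, −78 → 0 °C
Reagents that add atoms: iodomethane, CI
Why: Kinetic enolate alkylation, regiodefined because only C8 carries α-hydrogens (C10 is quaternary); the C8 configuration is irrelevant since C8 becomes sp2 in step 9.

**Step 9**
Reactants: 16 C8-methyl ketone
Product: 18 enone (C7=C8, C9=O), via trimethylsilyl enol ether 17 (not isolated)
Conditions: LiN(i-Pr)2, Me3SiCl, THF, −78 → 0 °C; then Pd(OAc)2 (1 equiv), MeCN, rt
Reagents that add atoms: none
Why: Saegusa–Ito oxidation, in which the only possible enol ether (C8=C9) is palladated at C8 and β-hydride elimination toward C7 gives the conjugated endocyclic enone, as with 2-methylcyclohexanone enol ethers.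

**Step 10**
Reactants: 18 enone
Product: 19 diene (C7=C8 and C9=C11)
Conditions: Ph3PCH3Br, KOtBu, toluene, 90 °C
Reagents that add atoms: methyltriphenylphosphonium bromide, C[P+](c1ccccc1)(c1ccccc1)c1ccccc1.[Br-]
Why: Wittig methylenation with a salt-free ylide in hot toluene, conditions suited to hindered ketones; the non-stabilised ylide should add 1,2 to the enone carbonyl, as it does with carvone.

**Step 11**
Reactants: 19 diene
Product: 21 homoallylic primary alcohol (C11–OH), via B-alkyl-9-borabicyclononane 20 (not isolated)
Conditions: 9-BBN, THF, 0 °C → rt; then NaOH, H2O2, 0 °C → rt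
Reagents that add atoms: hydrogen peroxide, OO
Why: Hydroboration–oxidation, in which 9-BBN places boron on the terminal C11 of the exocyclic alkene and delivers hydrogen to C9 from the face opposite the axial C10 methyl, so C11 ends cis to that methyl (C9 set by substrate control) while the trisubstituted C7=C8 alkene is left alone.

**Step 12**
Reactants: 21 homoallylic alcohol; 22 umbelliferone
Product: 23 acetonide-protected coumarinyl ether
Conditions: PPh3, DIAD, THF, 0 °C → rt
Reagents that add atoms: none
Why: Mitsunobu etherification of the primary alcohol with the acidic 7-hydroxycoumarin; no stereocentre is touched and the hindered ring-A oxygens are tied up in the acetonide.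

**Step 13**
Reactants: 23 acetonide-protected ether
Product: 24 target diol
Conditions: AcOH/H2O (4:1), 40 °C
Reagents that add atoms: none
Why: Acid-catalysed acetal hydrolysis of the strained trans-fused acetonide under conditions mild enough for the trisubstituted alkene, the aryl ether and the coumarin lactone.

**Compound list**

1 | (S)-carvone | CC1=CC[C@@H](CC1=O)C(C)=C | starting material
2 | methyl trimethylsilyl dimethylketene acetal (1-methoxy-2-methyl-1-(trimethylsilyloxy)prop-1-ene) | COC(O[Si](C)(C)C)=C(C)C | starting material
3 | methyl 2-methyl-2-[(1S,5S)-2-methyl-5-(prop-1-en-2-yl)-3-(trimethylsilyloxy)cyclohex-2-en-1-yl]propanoate (ester arm trans to isopropenyl) | CC1=C(O[Si](C)(C)C)C[C@@H](C(C)=C)C[C@@H]1C(C)(C)C(=O)OC | intermediate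
4 | methyl bromoacetate | COC(=O)CBr | starting material
5 | tris(dimethylamino)sulfonium enolate derived from 3 (C9–O−, C9=C10) | CC1=C([O-])C[C@@H](C(C)=C)C[C@@H]1C(C)(C)C(=O)OC.CN(C)[S+](N(C)C)N(C)C | intermediate (not isolated)
6 | keto diester (5S,7S,10R): cyclohexanone (C9=O) with CH3 and CH2CO2Me on C10, C(CH3)2CO2Me on C5 trans to CH2CO2Me, isopropenyl on C7 cis to CH2CO2Me | COC(=O)C[C@]1(C)[C@@H](C(C)(C)C(=O)OC)C[C@H](C(C)=C)CC1=O | intermediate
7 | α-methoxy hydroperoxide of 6 (C7 bears C(CH3)(OCH3)OOH, mixture at that carbon) | COC(=O)C[C@]1(C)[C@@H](C(C)(C)C(=O)OC)C[C@H](C(C)(OC)OO)CC1=O | intermediate (not isolated)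
8 | keto diester (5S,10R): as 6 but C7 is CH2 | COC(=O)C[C@]1(C)[C@@H](C(C)(C)C(=O)OC)CCCC1=O | intermediate
9 | dioxolane diester (5S,10R), key-step precursor: 1,4-dioxaspiro[4.5]decane with CH3 and CH2CO2Me on C10 and C(CH3)2CO2Me on C5, the two ester arms trans | COC(=O)C[C@]1(C)[C@@H](C(C)(C)C(=O)OC)CCCC12OCCO2 | intermediate
10 | 2,3-bis(trimethylsilyloxy)-11,12-dinordrim-2-en-9-one ethylene ketal, trans-fused (5-H anti to 10-CH3), C5 and C10 as in 9 | C[Si](C)(C)OC1=C(O[Si](C)(C)C)C(C)(C)[C@H]2CCCC3(OCCO3)[C@]2(C)C1 | intermediate
11 | 2-hydroxy-3-oxo ketol (2-OH equatorial, trans to 10-CH3), C9 ethylene ketal | C1CC[C@@H]2C(C)(C)C(=O)[C@@H](O)C[C@@]2(C)C13OCCO3 | intermediate (not isolated)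
12 | 3-hydroxy-2-oxo ketol (3-OH equatorial, cis to 10-CH3), C9 ethylene ketal | C1CC[C@@H]2C(C)(C)[C@H](O)C(=O)C[C@@]2(C)C13OCCO3 | intermediate (not isolated)
13 | 2,3-dihydroxy-11,12-dinordriman-9-one ethylene ketal, trans-fused, 2-OH and 3-OH trans-diequatorial (3-OH cis, 2-OH trans to 10-CH3) | C1CC[C@@H]2C(C)(C)[C@H](O)[C@@H](O)C[C@@]2(C)C13OCCO3 | intermediate
14 | 2,3-O-isopropylidene derivative of 2,3-dihydroxy-11,12-dinordriman-9-one (diol configuration as in 13) | C1CC[C@@H]2C(C)(C)[C@H](O3)[C@@H](OC3(C)C)C[C@@]2(C)C1=O | intermediate
15 | lithium C8=C9 enolate of 14 | C=1CC[C@@H]2C(C)(C)[C@H](O3)[C@@H](OC3(C)C)C[C@@]2(C)C=1[O-].[Li+] | intermediate (not isolated)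
16 | 2,3-O-isopropylidene-2,3-dihydroxy-11-nordriman-9-one (C8 epimer mixture) | CC1CC[C@@H]2C(C)(C)[C@H](O3)[C@@H](OC3(C)C)C[C@@]2(C)C1=O | intermediate
17 | C8=C9 trimethylsilyl enol ether of 16 | CC=1CC[C@@H]2C(C)(C)[C@H](O3)[C@@H](OC3(C)C)C[C@@]2(C)C=1O[Si](C)(C)C | intermediate (not isolated)
18 | 2,3-O-isopropylidene-2,3-dihydroxy-11-nordrim-7-en-9-one | CC1=CC[C@@H]2C(C)(C)[C@H](O3)[C@@H](OC3(C)C)C[C@@]2(C)C1=O | intermediate
19 | 2,3-O-isopropylidene-2,3-dihydroxydrima-7,9(11)-diene | CC1=CC[C@@H]2C(C)(C)[C@H](O3)[C@@H](OC3(C)C)C[C@@]2(C)C1=C | intermediate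
20 | B-(C11)-alkyl-9-borabicyclo[3.3.1]nonane from 19 (9-H anti, C11 cis to 10-CH3) | CC1=CC[C@@H]2C(C)(C)[C@H](O3)[C@@H](OC3(C)C)C[C@@]2(C)[C@@H]1CB3C4CCCC3CCC4 | intermediate (not isolated)
21 | 2,3-O-isopropylidene-2,3-dihydroxydrim-7-en-11-ol (C11 cis to 10-CH3) | CC1=CC[C@@H]2C(C)(C)[C@H](O3)[C@@H](OC3(C)C)C[C@@]2(C)[C@@H]1CO | intermediate
22 | umbelliferone (7-hydroxycoumarin) | O=c1ccc2ccc(O)cc2o1 | starting material
23 | 7-[(2,3-O-isopropylidene-2,3-dihydroxydrim-7-en-11-yl)oxy]coumarin | CC1=CC[C@@H]2C(C)(C)[C@H](O3)[C@@H](OC3(C)C)C[C@@]2(C)[C@@H]1COc1ccc2ccc(=O)oc2c1 | intermediate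
24 | 7-{[(2S,3S,5S,9R,10R)-2,3-dihydroxydrim-7-en-11-yl]oxy}-2H-chromen-2-one (CNP0124364.1) | CC1=CC[C@@H]2C(C)(C)[C@H](O)[C@@H](O)C[C@@]2(C)[C@@H]1COc1ccc2ccc(=O)oc2c1 | target

**Step count and risks**

Total step count: 13. Longest linear sequence: 13 steps, from (S)-carvone to 24.

Steps most likely to fail:

1. Step 5 (key step). Electron transfer to the neopentyl C3 ester may lag behind that to the C2 ester, so that silylation at C1, intermolecular coupling, or loss of the dioxolane through traces of hydrogen chloride erodes the ring closure. Fallback, forming the same C2–C3 bond by different chemistry: setting out from 9, LiAlH4 in THF should give the diol F1, and Dess–Martin oxidation the dialdehyde F2. An intramolecular benzoin condensation under N-heterocyclic carbene catalysis (3-benzyl-5-(2-hydroxyethyl)-4-methylthiazolium chloride, Et3N, EtOH, 70 °C) should then close ring A: the acyl anion equivalent forms at the unhindered C2 aldehyde and adds to the non-enolisable C3 aldehyde. The route is rejoined at ketol 12, which is reduced under the second-stage conditions of step 6.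

2. Step 6. The oxygen next to the carbonyl may be lost reductively at the ketyl stage, or protonation at C2 may follow kinetic rather than thermodynamic control, giving deoxygenated or epimeric material. Fallback, a regiodefined hydride route setting out from 10:
   - MeLi (2 equiv) in THF should give the dilithium enediolate F3.
   - One equivalent of MOMCl at −78 °C should cap the unhindered O2 (O3 is shielded by the C4 methyls), and NaOMe in MeOH protonates and equilibrates C2 to the equatorial 2-(methoxymethoxy) 3-ketone F4. This ketone can enolise only toward C2, so its carbonyl cannot migrate.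
   - NaBH4 should attack C3 from the face opposite the axial methyls and give the equatorial carbinol F5.
   - Aqueous HCl in THF removes the MOM group and the dioxolane to the diol ketone F6, and 2,2-dimethoxypropane with TsOH returns to the route at 14.

3. Step 2. C-alkylation of the tetrasubstituted enolate next to the bulky C5 arm may be slow, so that O-alkylation, proton transfer from the bromoacetate or attack of the enolate oxygen on the side-chain ester takes over. Fallback, a radical instead of a polar alkylation: setting out from 3, visible-light photoredox catalysis (Ir(ppy)3, 2,6-lutidine, MeCN, blue light) with 4 generates the electrophilic radical •CH2CO2Me, which adds to C10 on the face away from the C5 arm. Oxidation of the resulting α-silyloxy radical and loss of the silyl group return the route at 6; no new compound is made (F0).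

**Further compounds**

F1 | step 5 | diol from reduction of both esters of 9 (C2 and C3 as CH2OH, C9 ethylene ketal) | OCC[C@]1(C)[C@@H](C(C)(C)CO)CCCC12OCCO2
F2 | step 5 | dialdehyde (C2 and C3 as CHO, C9 ethylene ketal) | O=CC[C@]1(C)[C@@H](C(C)(C)C=O)CCCC12OCCO2
F3 | step 6 | dilithium 2,3-enediolate of the trans-decalin, C9 ethylene ketal | [Li+].[Li+].[O-]C1=C([O-])C(C)(C)[C@H]2CCCC3(OCCO3)[C@]2(C)C1
F4 | step 6 | 2-(methoxymethoxy)-3-oxo compound (2-O equatorial), C9 ethylene ketal | C1CC[C@@H]2C(C)(C)C(=O)[C@@H](OCOC)C[C@@]2(C)C13OCCO3
F5 | step 6 | 2-(methoxymethoxy)-3-hydroxy compound (both oxygens equatorial), C9 ethylene ketal | C1CC[C@@H]2C(C)(C)[C@H](O)[C@@H](OCOC)C[C@@]2(C)C13OCCO3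
F6 | step 6 | 2,3-dihydroxy-11,12-dinordriman-9-one (trans-diequatorial diol, free ketone) | C1CC[C@@H]2C(C)(C)[C@H](O)[C@@H](O)C[C@@]2(C)C1=O
F0 | step 2 | none | none
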